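**Retrosynthetic overview**
1. Key disconnection C8–C12. The cyclopentenone ring (methine C8, ketone C9, chloro-alkene C10=C11, tertiary carbinol C12) is the Piancatelli image of a 2,5-disubstituted 3-chlorofuran: furan C2–C5 become C9–C12, the furan O becomes C9=O and water gives C12–OH. A 4π-conrotatory closure of a pentadienyl cation forms C8–C12, as in the oxidopentadienyl-cation cyclisation presumed for marine prostanoid biosynthesis.
2. The C8 carbinol of the precursor is stereorandom, since both epimers converge on ionisation. C7 directs the sense of conrotation and so sets C12. C8 is formed cis to the octenyl chain and is then equilibrated to the trans (natural) configuration.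
3. C8–C9: a 2-furyllithium adds to a C1–C8 aldehyde. Its all-syn C5–C7 triol is C2–C4 of D-xylose; C1–C3 come from a lactol Wittig reaction and C8 is xylose C5.
4. Furan: 3-bromofuran receives Cl at C3 (future C10), Sn at C2 (latent Li) and the (Z)-octenyl chain at C5 (future C12 side chain).
5. Ring order: the single carbocycle is closed in step 10; removal of the ether protecting groups and triacetylation finish the synthesis.

Key step: step 10

Remarks: prostanoid numbering is used (C1 = ester carbon; C8 and C12 = ring carbons bearing the two chains; C9 = ketone; C10 = C–Cl). The target SMILES corresponds to (5S,6R,7R,8R,12S,14Z). NAP = 2-naphthylmethyl. By analogy with 5-methyl-2-furylcarbinols, the Piancatelli step is assumed to place the new hydroxyl trans to the C8 substituent; this is why C8 is equilibrated in step 11.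

**Step 1**
Reactants: 1 (2Z)-oct-2-en-1-ol
Product: 2 (2Z)-1-bromooct-2-ene
Conditions: CBr4, PPh3, CH2Cl2, 0 °C
Reagents that add atoms: carbon tetrabromide, BrC(Br)(Br)Br
Why: Appel bromination of a primary allylic alcohol is an SN2 displacement at carbon under neutral conditions and should leave the (Z)-alkene untouched.

**Step 2**
Reactants: 3 3-bromofuran
Product: 7 tributyl(3-chlorofuran-2-yl)stannane, via 3-furyllithium 4 (not isolated), via 3-chlorofuran 5 (not isolated), via (3-chlorofuran-2-yl)lithium 6 (not isolated)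
Conditions: n-BuLi (1.0 equiv), THF, −78 °C; C2Cl6 (1.0 equiv), −78 °C; LDA, −78 °C; Bu3SnCl, −78 °C → rt
Reagents that add atoms: hexachloroethane, ClC(Cl)(Cl)C(Cl)(Cl)Cl; tributyltin chloride, CCCC[Sn](Cl)(CCCC)CCCC
Why: Bromine–lithium exchange below the temperature at which 3-furyllithium isomerises, electrophilic chlorination with C2Cl6, LDA lithiation at C2 (the position flanked by O and Cl, as with 3-bromofuran) and stannylation are standard organolithium operations, telescoped so that volatile 3-chlorofuran need not be isolated; tin blocks C2 and serves later as a latent lithium.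

**Step 3**
Reactants: 7 tributyl(3-chlorofuran-2-yl)stannane; 2 (2Z)-1-bromooct-2-ene
Product: 9 tributyl{3-chloro-5-[(2Z)-oct-2-en-1-yl]furan-2-yl}stannane, via [4-chloro-5-(tributylstannyl)furan-2-yl]lithium 8 (not isolated)
Conditions: LiTMP, THF, −78 °C; then 2, −78 → 0 °C
Reagents that add atoms: none
Why: The amide base removes the only remaining α-proton (C5–H) without attacking tin, and the 2-furyllithium displaces the primary allylic bromide by SN2 with retention of the Z geometry (alkylation of furyllithiums with allylic bromides).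

**Step 4**
Reactants: 10 methyl β-D-xylopyranoside
Product: 11 methyl 2,3,4-tri-O-(naphthalen-2-ylmethyl)-β-D-xylopyranoside
Conditions: NaH, 2-(bromomethyl)naphthalene, Bu4NI (cat.), DMF, 0 °C → rt
Reagents that add atoms: 2-(bromomethyl)naphthalene, BrCCc1ccc2ccccc2c1
Why: Williamson etherification of the three secondary hydroxyls; C2–C4 of D-xylose, the future all-syn C5–C7 centres, come from the chiral pool and are not touched.

**Step 5**
Reactants: 11 methyl 2,3,4-tri-O-(naphthalen-2-ylmethyl)-β-D-xylopyranoside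
Product: 12 2,3,4-tri-O-(naphthalen-2-ylmethyl)-D-xylopyranose (α/β lactol)
Conditions: AcOH, 1 M aq. H2SO4 (cat.), 85 °C
Reagents that add atoms: water, O
Why: Acid-catalysed glycoside hydrolysis through the oxocarbenium ion; naphthylmethyl ethers have the acid stability of benzyl ethers.

**Step 6**
Reactants: 12 2,3,4-tri-O-(naphthalen-2-ylmethyl)-D-xylopyranose
Product: 14 methyl (3Z,5S,6R,7R)-8-hydroxy-5,6,7-tris(naphthalen-2-ylmethoxy)oct-3-enoate, via (3Z,5S,6R,7R)-8-hydroxy-5,6,7-tris(naphthalen-2-ylmethoxy)oct-3-enoic acid 13 (not isolated)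
Conditions: (2-carboxyethyl)triphenylphosphonium bromide, NaHMDS, THF, −78 → 0 °C, then 12, 0 °C → rt; aq. HCl work-up; TMSCHN2, PhMe/MeOH, 0 °C
Reagents that add atoms: (2-carboxyethyl)triphenylphosphonium bromide, OC(=O)CC[P+](c1ccccc1)(c1ccccc1)c1ccccc1.[Br-]; (trimethylsilyl)diazomethane, C[Si](C)(C)C=[N+]=[N-]
Why: Wittig olefination of the open-chain aldehyde form of a lactol with a non-stabilised carboxy ylide (the lactol Wittig of prostaglandin chemistry) adds C1–C3 and frees the C8 hydroxyl from the ring, the alkene geometry being irrelevant; the crude acid is methylated with the diazoalkane.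

**Step 7**
Reactants: 14 methyl (3Z,5S,6R,7R)-8-hydroxy-5,6,7-tris(naphthalen-2-ylmethoxy)oct-3-enoate
Product: 15 methyl (5S,6R,7R)-8-hydroxy-5,6,7-tris(naphthalen-2-ylmethoxy)octanoate
Conditions: H2 (1 atm), RhCl(PPh3)3 (cat.), PhH/EtOH, rt
Reagents that add atoms: none
Why: Homogeneous hydrogenation with Wilkinson's catalyst saturates the disubstituted alkene without hydrogenolysis of the naphthylmethyl ethers.

**Step 8**
Reactants: 15 methyl (5S,6R,7R)-8-hydroxy-5,6,7-tris(naphthalen-2-ylmethoxy)octanoate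
Product: 16 methyl (5S,6R,7S)-5,6,7-tris(naphthalen-2-ylmethoxy)-8-oxooctanoate
Conditions: Dess–Martin periodinane, CH2Cl2, 0 °C → rt
Reagents that add atoms: none
Why: Dess–Martin oxidation of the primary alcohol proceeds without base, so the α-alkoxy centre C7 should not epimerise; the aldehyde is used directly.

**Step 9**
Reactants: 9 tributyl{3-chloro-5-[(2Z)-oct-2-en-1-yl]furan-2-yl}stannane; 16 methyl (5S,6R,7S)-5,6,7-tris(naphthalen-2-ylmethoxy)-8-oxooctanoate
Product: 18 methyl (5S,6R,7R,8RS)-8-{3-chloro-5-[(2Z)-oct-2-en-1-yl]furan-2-yl}-8-hydroxy-5,6,7-tris(naphthalen-2-ylmethoxy)octanoate, via {3-chloro-5-[(2Z)-oct-2-en-1-yl]furan-2-yl}lithium 17 (not isolated)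
Conditions: n-BuLi (1.0 equiv per 9), THF, −78 °C; then 16, −78 °C; aq. NH4Cl at −78 °C
Reagents that add atoms: none
Why: Tin–lithium exchange gives the 2-furyllithium regiospecifically (no deprotonation of the furfurylic/allylic CH2), and its 1,2-addition to the aldehyde at −78 °C outpaces attack on the methyl ester; the C8 configuration does not matter because step 10 erases it.

**Step 10**
Reactants: 18 methyl (5S,6R,7R,8RS)-8-{3-chloro-5-[(2Z)-oct-2-en-1-yl]furan-2-yl}-8-hydroxy-5,6,7-tris(naphthalen-2-ylmethoxy)octanoate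
Product: 21 methyl (5S,6R,7R,8S,12S,14Z)-10-chloro-12-hydroxy-5,6,7-tris(naphthalen-2-ylmethoxy)-9-oxoprosta-10,14-dien-1-oate, via furfuryl (2-alkylidenefuranium) cation 19 (not isolated), via 9,12-dihydroxypentadienyl cation 20 (not isolated)
Conditions: ZnCl2 (2 equiv), 1,4-dioxane/H2O (3:2), pH ca. 5, 85 °C
Reagents that add atoms: water, O
Why: Zn(II)-assisted loss of the C8 hydroxyl from either epimer of 18 gives the same furfuryl cation 19 (stereoconvergent); water adds at the octenyl-bearing furan carbon C12, the hemiketal opens to the (10E)-pentadienyl cation 20, and a thermal 4π-conrotatory electrocyclisation forms the C8–C12 bond and leaves the O-protonated enone of 21. The closest known reaction type is the Piancatelli rearrangement of 5-alkyl-2-furylcarbinols to 4-alkyl-4-hydroxy-5-substituted cyclopent-2-enones (ZnCl2, aqueous dioxane), here with a 3-chloro substituent that becomes the C10 vinyl chloride. The five-membered ring closes as a 4π-electron conrotatory closure of the pentadienyl cation (formally a 5-(enolendo)-exo-trig aldol, allowed because it is pericyclic). C8 and C12 are created together: conrotation with the C7 chain and the C12 hydroxyl both "outside" places C12–OH trans to the C8 chain, and the sense of rotation is set by C7 in a Felkin-type arrangement (new bond at C8 anti to the C7–C6 bond, H-7 "inside" next to the C9 hydroxyl, the C7 ether "outside"), which leads to 12S,8S. The step needs water to attack C12 rather than C8 (reversible) or C10 (chlorine-bearing), facial discrimination by C7 (helped by the bulky, non-chelating naphthylmethyl ether in an aqueous medium), and survival of the methyl ester and ethers at pH 5. C8 is deliberately formed as the 8-epimer and is corrected in step 11.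

**Step 11**
Reactants: 21 methyl (5S,6R,7R,8S,12S,14Z)-10-chloro-12-hydroxy-5,6,7-tris(naphthalen-2-ylmethoxy)-9-oxoprosta-10,14-dien-1-oate
Product: 22 methyl (5S,6R,7R,8R,12S,14Z)-10-chloro-12-hydroxy-5,6,7-tris(naphthalen-2-ylmethoxy)-9-oxoprosta-10,14-dien-1-oate
Conditions: DBU (0.1 equiv), CH2Cl2, 0 °C → rt
Reagents that add atoms: none
Why: Reversible enolisation at C8 should equilibrate the cis-dialkyl ring to the more stable isomer with the two carbon chains trans and the small C12–OH cis to the C8 chain (the base-mediated 8-epimerisation known for 8-iso prostanoids), the C7 alkoxide being a poor leaving group for β-elimination.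

**Step 12**
Reactants: 22 methyl (5S,6R,7R,8R,12S,14Z)-10-chloro-12-hydroxy-5,6,7-tris(naphthalen-2-ylmethoxy)-9-oxoprosta-10,14-dien-1-oate
Product: 24 punaglandin 2, methyl (5S,6R,7R,8R,12S,14Z)-5,6,7-triacetoxy-10-chloro-12-hydroxy-9-oxoprosta-10,14-dien-1-oate, via methyl (5S,6R,7R,8R,12S,14Z)-10-chloro-5,6,7,12-tetrahydroxy-9-oxoprosta-10,14-dien-1-oate 23 (not isolated)
Conditions: DDQ (3.5 equiv), CH2Cl2/pH 7 buffer (10:1), 0 °C → rt; aqueous NaHCO3 wash; then Ac2O, pyridine, 0 °C
Reagents that add atoms: acetic anhydride, CC(=O)OC(C)=O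
Why: Oxidative cleavage of naphthylmethyl ethers by DDQ is neutral and should spare the Z-alkene, the chloroenone and the tertiary alcohol, and acetic anhydride in pyridine without DMAP acetylates the three secondary hydroxyls while leaving the tertiary C12–OH free; the triol is acetylated without isolation so that the C5 hydroxyl cannot lactonise onto the C1 ester.

**Compound list**
1 | (2Z)-oct-2-en-1-ol | CCCCC/C=C\CO | starting material
2 | (2Z)-1-bromooct-2-ene | CCCCC/C=C\CBr | intermediate
3 | 3-bromofuran | Brc1ccoc1 | starting material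
4 | 3-furyllithium | [Li]c1ccoc1 | intermediate (not isolated)
5 | 3-chlorofuran | Clc1ccoc1 | intermediate (not isolated)
6 | (3-chlorofuran-2-yl)lithium | [Li]c1occc1Cl | intermediate (not isolated)
7 | tributyl(3-chlorofuran-2-yl)stannane | CCCC[Sn](CCCC)(CCCC)c1occc1Cl | intermediate
8 | [4-chloro-5-(tributylstannyl)furan-2-yl]lithium | [Li]c1cc(Cl)c([Sn](CCCC)(CCCC)CCCC)o1 | intermediate (not isolated)
9 | tributyl{3-chloro-5-[(2Z)-oct-2-en-1-yl]furan-2-yl}stannane | CCCCC/C=C\Cc1cc(Cl)c([Sn](CCCC)(CCCC)CCCC)o1 | intermediate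
10 | methyl β-D-xylopyranoside | CO[C@@H]1OC[C@@H](O)[C@H](O)[C@H]1O | starting material
11 | methyl 2,3,4-tri-O-(naphthalen-2-ylmethyl)-β-D-xylopyranoside | CO[C@@H]1OC[C@@H](OCc2ccc3ccccc3c2)[C@H](OCc2ccc3ccccc3c2)[C@H]1OCc1ccc2ccccc2c1 | intermediate
12 | 2,3,4-tri-O-(naphthalen-2-ylmethyl)-D-xylopyranose (α/β) | OC1OC[C@@H](OCc2ccc3ccccc3c2)[C@H](OCc2ccc3ccccc3c2)[C@H]1OCc1ccc2ccccc2c1 | intermediate
13 | (3Z,5S,6R,7R)-8-hydroxy-5,6,7-tris(naphthalen-2-ylmethoxy)oct-3-enoic acid | OC[C@@H](OCc1ccc2ccccc2c1)[C@H](OCc1ccc2ccccc2c1)[C@@H](OCc1ccc2ccccc2c1)/C=C\CC(=O)O | intermediate (not isolated)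
14 | methyl (3Z,5S,6R,7R)-8-hydroxy-5,6,7-tris(naphthalen-2-ylmethoxy)oct-3-enoate | OC[C@@H](OCc1ccc2ccccc2c1)[C@H](OCc1ccc2ccccc2c1)[C@@H](OCc1ccc2ccccc2c1)/C=C\CC(=O)OC | intermediate
15 | methyl (5S,6R,7R)-8-hydroxy-5,6,7-tris(naphthalen-2-ylmethoxy)octanoate | OC[C@@H](OCc1ccc2ccccc2c1)[C@H](OCc1ccc2ccccc2c1)[C@@H](OCc1ccc2ccccc2c1)CCCC(=O)OC | intermediate
16 | methyl (5S,6R,7S)-5,6,7-tris(naphthalen-2-ylmethoxy)-8-oxooctanoate | O=C[C@@H](OCc1ccc2ccccc2c1)[C@H](OCc1ccc2ccccc2c1)[C@@H](OCc1ccc2ccccc2c1)CCCC(=O)OC | intermediate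
17 | {3-chloro-5-[(2Z)-oct-2-en-1-yl]furan-2-yl}lithium | [Li]c1oc(C/C=C\CCCCC)cc1Cl | intermediate (not isolated)
18 | methyl (5S,6R,7R,8RS)-8-{3-chloro-5-[(2Z)-oct-2-en-1-yl]furan-2-yl}-8-hydroxy-5,6,7-tris(naphthalen-2-ylmethoxy)octanoate | CCCCC/C=C\Cc1cc(Cl)c(o1)C(O)[C@@H](OCc1ccc2ccccc2c1)[C@H](OCc1ccc2ccccc2c1)[C@@H](OCc1ccc2ccccc2c1)CCCC(=O)OC | intermediate
19 | furfuryl cation from 18 (3-chloro-5-octenyl-2-alkylidenefuranium, C8 planar) | CCCCC/C=C\CC1=[O+]C(=C[C@@H](OCc2ccc3ccccc3c2)[C@H](OCc2ccc3ccccc3c2)[C@@H](OCc2ccc3ccccc3c2)CCCC(=O)OC)C(Cl)=C1 | intermediate (not isolated)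
20 | 9,12-dihydroxypentadienyl cation (C8–C12; 10E, C7 "outside"), drawn as the C12 O-protonated dienone enol | CCCCC/C=C\CC(=[OH+])/C=C(Cl)\C(O)=C\[C@@H](OCc1ccc2ccccc2c1)[C@H](OCc1ccc2ccccc2c1)[C@@H](OCc1ccc2ccccc2c1)CCCC(=O)OC | intermediate (not isolated)
21 | methyl (5S,6R,7R,8S,12S,14Z)-10-chloro-12-hydroxy-5,6,7-tris(naphthalen-2-ylmethoxy)-9-oxoprosta-10,14-dien-1-oate (8-epi; C12–OH trans to the C8 chain) | CCCCC/C=C\C[C@@]1(O)C=C(Cl)C(=O)[C@H]1[C@@H](OCc1ccc2ccccc2c1)[C@H](OCc1ccc2ccccc2c1)[C@@H](OCc1ccc2ccccc2c1)CCCC(=O)OC | intermediate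
22 | methyl (5S,6R,7R,8R,12S,14Z)-10-chloro-12-hydroxy-5,6,7-tris(naphthalen-2-ylmethoxy)-9-oxoprosta-10,14-dien-1-oate | CCCCC/C=C\C[C@@]1(O)C=C(Cl)C(=O)[C@@H]1[C@@H](OCc1ccc2ccccc2c1)[C@H](OCc1ccc2ccccc2c1)[C@@H](OCc1ccc2ccccc2c1)CCCC(=O)OC | intermediate
23 | methyl (5S,6R,7R,8R,12S,14Z)-10-chloro-5,6,7,12-tetrahydroxy-9-oxoprosta-10,14-dien-1-oate | CCCCC/C=C\C[C@@]1(O)C=C(Cl)C(=O)[C@@H]1[C@@H](O)[C@H](O)[C@@H](O)CCCC(=O)OC | intermediate (not isolated)
24 | punaglandin 2 | CCCCC/C=C\C[C@@]1(O)C=C(Cl)C(=O)[C@@H]1[C@@H](OC(C)=O)[C@H](OC(C)=O)[C@H](CCCC(=O)OC)OC(C)=O | target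

**Totals**
Total step count: 12. Longest linear sequence: 9 steps (steps 4–12, from methyl β-D-xylopyranoside).

**Steps most likely to fail**

Step 10 (key step). The furfuryl system is deactivated by the C10 chlorine and the C7 ether, so ionisation and closure may be slow. Loss of H-13 from the cation (migration of the 14,15 double bond towards the ring) and oligomerisation could then overtake the electrocyclisation. The two senses of conrotation may also be poorly discriminated, in which case the C12 epimers would be separated at the stage of 22. The fallback forms the ring on a chlorine-free furan, where the 5-alkylfurylcarbinol precedent applies directly, and introduces chlorine afterwards. It sets out from bromide 2 and aldehyde 16. Furan is lithiated (n-BuLi, THF) and alkylated with 2 to give 2-[(2Z)-oct-2-en-1-yl]furan F1. Its 5-lithio derivative is added to 16 to give the chlorine-free furylcarbinol F2. ZnCl2 in aqueous dioxane should give the 10-deschloro 8-epi-cyclopentenone F3. Nucleophilic epoxidation of the enone (t-BuOOH, DBU), which also equilibrates C8, gives the 10,11-epoxy ketone F4. HCl in CHCl3 opens the epoxide at the α-carbon to the 10-chloro-11-hydroxy ketone F5. Dehydration of F5 (MsCl, Et3N if it does not occur spontaneously) gives the α-chloro enone and comes back to the route at 22.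

Step 11. β-Elimination of the C7 alkoxide from the dienolate (to the cross-conjugated 7-ene) may compete with simple proton exchange, or the equilibrium may not lie far enough on the side of 22. The fallback replaces thermodynamic control by kinetic protonation. It sets out from 21. TESOTf and Et3N give the bis(triethylsilyl) dienol ether F6 (C9 silyl enol ether, C12 silyl ether). HF·pyridine at low temperature protonates C8 from the face opposite the bulky C12 siloxy group and removes both silyl groups, coming back at 22.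

Step 6. The β-carboxy ylide may collapse to acrylate and triphenylphosphine before it reacts, and the basic medium may cause β-elimination or C5 epimerisation of the open-chain aldehyde. The fallback builds C1–C3 by olefin metathesis. It sets out from lactol 12. Methylenation with Ph3P=CH2 gives (2R,3R,4S)-2,3,4-tris(naphthalen-2-ylmethoxy)hex-5-en-1-ol F7. Cross-metathesis with methyl but-3-enoate (Grubbs second-generation catalyst) gives methyl (3E,5S,6R,7R)-8-hydroxy-5,6,7-tris(naphthalen-2-ylmethoxy)oct-3-enoate F8. Hydrogenation under the conditions of step 7 comes back at 15.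

**Further compounds**
F1 | step 10 | 2-[(2Z)-oct-2-en-1-yl]furan | CCCCC/C=C\Cc1ccco1
F2 | step 10 | 10-deschloro analogue of 18: methyl (5S,6R,7R,8RS)-8-hydroxy-5,6,7-tris(naphthalen-2-ylmethoxy)-8-{5-[(2Z)-oct-2-en-1-yl]furan-2-yl}octanoate | CCCCC/C=C\Cc1ccc(o1)C(O)[C@@H](OCc1ccc2ccccc2c1)[C@H](OCc1ccc2ccccc2c1)[C@@H](OCc1ccc2ccccc2c1)CCCC(=O)OC
F3 | step 10 | 10-deschloro analogue of 21 (8-epi; C12–OH trans to the C8 chain) | CCCCC/C=C\C[C@@]1(O)C=CC(=O)[C@H]1[C@@H](OCc1ccc2ccccc2c1)[C@H](OCc1ccc2ccccc2c1)[C@@H](OCc1ccc2ccccc2c1)CCCC(=O)OC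
F4 | step 10 | 10,11-epoxy-10,11-dihydro-10-deschloro analogue of 22 (C8 as in 22; epoxide configuration of no consequence) | CCCCC/C=C\C[C@@]1(O)C2OC2C(=O)[C@@H]1[C@@H](OCc1ccc2ccccc2c1)[C@H](OCc1ccc2ccccc2c1)[C@@H](OCc1ccc2ccccc2c1)CCCC(=O)OC
F5 | step 10 | 10-chloro-11-hydroxy-10,11-dihydro analogue of 22 (C10/C11 configuration of no consequence) | CCCCC/C=C\C[C@@]1(O)C(O)C(Cl)C(=O)[C@@H]1[C@@H](OCc1ccc2ccccc2c1)[C@H](OCc1ccc2ccccc2c1)[C@@H](OCc1ccc2ccccc2c1)CCCC(=O)OC
F6 | step 11 | 9,12-bis(triethylsilyl) dienol ether of 21 (C8=C9 enol ether, C12 silyl ether) | CCCCC/C=C\C[C@@]1(O[Si](CC)(CC)CC)C=C(Cl)C(O[Si](CC)(CC)CC)=C1[C@@H](OCc1ccc2ccccc2c1)[C@H](OCc1ccc2ccccc2c1)[C@@H](OCc1ccc2ccccc2c1)CCCC(=O)OC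
F7 | step 6 | (2R,3R,4S)-2,3,4-tris(naphthalen-2-ylmethoxy)hex-5-en-1-ol | OC[C@@H](OCc1ccc2ccccc2c1)[C@H](OCc1ccc2ccccc2c1)[C@@H](OCc1ccc2ccccc2c1)C=C
F8 | step 6 | methyl (3E,5S,6R,7R)-8-hydroxy-5,6,7-tris(naphthalen-2-ylmethoxy)oct-3-enoate | OC[C@@H](OCc1ccc2ccccc2c1)[C@H](OCc1ccc2ccccc2c1)[C@@H](OCc1ccc2ccccc2c1)/C=C/CC(=O)OC
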